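The time allowed, 80 s, is the measure to hold this flask against, and the thing to watch while repeating the run is the sum c_J.E.J + c_G, from which L is drawn.

| flask | E | J | time |
|---|---|---|---|
| noon | 0.28 M | 0.400 equiv | 80 s |
| spring | 0.28 M | 0.600 equiv | 80 s |
| autumn | 0.28 M | 1.00 equiv | 80 s |
| winter | 0.28 M | 1.50 equiv | 80 s |

    E + J → E.J (k1 = 0.10 M⁻¹ s⁻¹)
    J + E.J ⇌ J.E.J (K2 = 4.4 M⁻¹, k2 = 0.38 M⁻¹ s⁻¹)
    J.E.J ⇌ G (K3 = 0.11, k3 = 0.085 s⁻¹)
    G → L (k4 = 0.076 s⁻¹)

- "hardly changes" means that all values lie within two and a half points (for a concentration: within two and a half percent of the largest)
- run time (noon): 80 s

- amount of L at the end, in percent of the E charged for noon, spring, autumn, winter, in this order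
- the course of these numbers from the first flask to the last (falls, then rises / rises all the way / rises, then falls / falls all the way / hardly changes)

Two chemists dispute this before any run. The first holds that the chain passes material on quickly: in noon J.E.J has a forward half-life of 8.2 s on the way to G, and G one of 9.1 s on the way to L, both far shorter than the time allowed, so L should climb toward the ceiling of two J per L, 20.0% of the E charged in noon and 75.0% in winter.

The second answers that those half-lives count one direction, whereas in noon J.E.J and G relax toward each other with a half-life of 0.808 s, much shorter than that of G, so the two form one pool in pre-equilibrium, of which G is the share 9.91%.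

I follow that view by hand. The pool drains into L at the leak constant 0.00753 s⁻¹, the rate constant of the last step times the share of G in the pool; no charge enters it, so noon and winter have the same value, and its half-life of 92.1 s is longer than the time allowed. Counting what is left and not what is made, a pool standing from the first second keeps 54.7% of itself over the run, so even a pool as large as the ceiling from the start gives L of 9.05% in noon and 33.9% in winter. The real pool has to be built first, and the constant of step 2 times the charged c_J, the ratio of c_J.E.J to c_E.J at equilibrium with J at that level, is 0.49 in noon and 1.85 in winter, so I expect a row far under these bounds and rising; my reckoning ends there, with bounds and a direction and no row.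

The forecast sides with the second chemist, giving 1.2%, 2.8%, 6.4% and 11.5%, a course that rises all the way, on the judgement that at the end “a small slow leak has reached L”; its figures come, by its own account, from a rough march through time, whereas my reckoning gives bounds and no row.

The simulation gives 1.33%, 2.69%, 6.12% and 11.0%, a course that rises all the way, and the forecast holds.

In winter the pool stood at 24.4% at 40.0 s and 22.4% at 80.0 s, and the leak acting on it, weighted by Simpson's rule from an empty start, gives 12.0% of L beside the 11.0% found; the pool of noon gives 1.51% beside 1.33%. The first chemist's view has its region in the run without the undoing of G into J.E.J, which together with the short time allowed holds L down in part in winter: without the undoing winter reaches 43.4%, and with it kept but 800 s allowed, 48.0%.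

All constants are made up; the result is computed.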